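The data come from a simulation for substances that don't exist, and the scatter is random.

In a one-step world substrate falls pseudo-first-order with one constant set by the catalyst, and the catalyst, the smallest charge, is not consumed, so among flasks of one substrate charge I compare catalyst multiplied by time.

the same everywhere: gas 63 mM (held)
- east: substrate 0.12 M; free catalyst 0.84 mM; run made earlier
- south-east: substrate 0.12 M; free catalyst 1.3 mM; run made earlier
- north: substrate 0.060 M; free catalyst 0.60 mM; run made earlier
- flask: substrate 0.12 M; free catalyst 0.60 mM; time 10 d

| run | time / d | product / % | substrate / % |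
|---|---|---|---|
| east | 0.500 | 22.8 | 76.9 |
| east | 0.833 | 34.6 | 64.0 |
| east | 1.25 | 47.2 | 52.2 |
| east | 2.00 | 63.5 | 36.4 |
| east | 4.00 | 84.4 | 15.1 |
| east | 6.00 | 93.3 | 6.1 |
| south-east | 0.500 | 32.5 | 67.0 |
| south-east | 0.833 | 47.6 | 51.2 |
| south-east | 1.25 | 61.6 | 37.6 |
| south-east | 2.00 | 77.0 | 22.4 |
| south-east | 4.00 | 93.9 | 6.4 |
| south-east | 6.00 | 97.8 | 1.7 |
| north | 0.500 | 24.2 | 75.3 |
| north | 0.833 | 37.0 | 62.5 |
| north | 1.67 | 59.0 | 40.6 |
| north | 3.00 | 78.9 | 20.9 |
| north | 6.00 | 94.9 | 4.9 |

(scatter of a reading: 0.3 percentage points)

- at the start none of the gas is in solution
- partner is what gas becomes in solution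

- amount of product at 10 d, in percent of the substrate charged
- concentration of partner in solution at 10 d, in percent of saturation

The south-east run shares this flask's substrate charge, and against it the flask's 10 d come to 4.62 d; that is the matched time, a flask's time multiplied by its catalyst charge and divided by the run's. The readings allow it: 1.25 d of the east run match 0.808 d of the south-east run, and the east run's 52.2 % of substrate stands beside the south-east run's 51.2 % at 0.833 d.

Two extreme flasks can be reckoned in the head. With the south-east run's first constant as read, scaled to this flask as 0.370 /d, held throughout, 2.47 % of the substrate stays; with its late constant as read, scaled to 0.306 /d, 4.69 % stays. I expect the real flask to begin on the faster constant and sag towards the other, so I place it between them. Interpolating the logarithm of substrate at the matched time, I reckon 4.26 % of substrate, hence 95.7 % of product; the matched time says nothing of partner.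

The forecast, reckoned its own way, gives 95.5 % of product and 99 % of saturation: “Partner should be essentially saturated”.

The flask gives 95.9 % of product and 82.1 % of saturation, below the forecast's partner, with 3.79 % of substrate left.

    partner + catalyst intermediate A → catalyst intermediate B (k = 1.30 /M/s)
    partner → decomposed reagent (k = 7.30 × 10⁻⁶ /s)
    gas ⇌ partner, rate k3*(csat - [partner]) (kL = 3.50 × 10⁻⁵ /s)
    catalyst intermediate B → by-product + catalyst intermediate C (k = 0.00370 /s)
    catalyst intermediate C ⇌ free catalyst + product (K = 0.0460 M, k = 0.00270 /s)
    substrate + free catalyst → catalyst intermediate A (k = 0.0210 /M/s)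

Partner's decomposition alone has a half-life of 1.1 d, shorter than the 10 d of the flask. The same flask read at 2.5 d has a matched time of 1.15 d, between the south-east readings at 0.833 d and 1.25 d, and interpolating there gives 40.4 % of substrate. That neighbouring flask holds 59.4 % of product and 40 % of substrate.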